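**Outline**

- Cuts: first the two benzoate C–O bonds at O5 and O7. Then C7 goes back to the ester oxidation level, the C3–O and C4–O bonds are removed (osmylation), and last the C5–O and C6–O bonds, which leads to ethyl benzoate.
- Enabling feature: C1–C6 plus the exocyclic C7 are the carbon skeleton of a benzoate. The cis C5–O/C6–O pair beside C1 is the ortho,meta cis-dihydrodiol of that arene, C1=C2 is one leftover arene double bond, and the cis C3/C4 diol on the opposite face is the osmylation product of the other.
- Forward: the carbocycle is never built, because the benzene ring of ethyl benzoate is dearomatised enzymatically. The two diol oxygens are told apart at once (silyl on O5, methoxymethyl on O6). C3=C4 is then dihydroxylated and masked as a temporary dioxolane, the only ring closed. The ester is reduced, O5 is freed, and both benzoates go on in one operation.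
- Stereochemistry: C5 and C6 (absolute) come from the enzyme; C3 and C4 are relayed by osmylation anti to the C5/C6 oxygens; nothing is inverted later.

Key step: step 1

Locants and faces used throughout: C1 bears C7, C1=C2, and C3 to C6 follow round the ring. With C1→C6 drawn counter-clockwise, β (O5, O6) points to the viewer and α (O3, O4) away.

**Route**

Step 1
Reactants: 1 ethyl benzoate
Product: 2 ethyl (5S,6R)-5,6-dihydroxycyclohexa-1,3-diene-1-carboxylate
Conditions: whole cells of E. coli JM109(pDTG601A) expressing toluene dioxygenase (no diol dehydrogenase), IPTG, glucose feed, air (O2), pH 7, 30–35 °C; EtOAc extraction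
Reagents that add atoms: dioxygen, O=O
Why: The Rieske-type non-haem iron dioxygenase draws two electrons from NADH (recycled by the glucose metabolism of the cell, so it acts catalytically), activates O2 at its mononuclear iron site and passes both oxygen atoms to the same face of the ortho,meta edge of the bound arene, which breaks aromaticity and leaves the C1=C2/C3=C4 diene. The closest known reaction type is the whole-cell toluene dioxygenase cis-dihydroxylation of monosubstituted benzenes such as toluene, halobenzenes and alkyl benzoates. No ring is closed, since the benzene ring itself becomes the carbocycle, so there is no closure mode to assign. Both new stereocentres (C5 S, C6 R) are fixed by the active-site pocket, which presents one enantioface of the arene, and their cis relationship follows from the same-face delivery of the two oxygen atoms. The step needs ortho,meta rather than ipso,ortho or meta,para regiochemistry, a single enantiomer and survival of the diol. The single small ester substituent of the substrate orients the ring in the pocket and secures the first two, and the missing dehydrogenase in the host prevents re-aromatisation to the catechol.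

Step 2
Reactants: 2 ethyl (5S,6R)-5,6-dihydroxycyclohexa-1,3-diene-1-carboxylate
Product: 3 ethyl (5S,6R)-5-(tert-butyldimethylsilyloxy)-6-hydroxycyclohexa-1,3-diene-1-carboxylate
Conditions: TBSCl (1.05 equiv), imidazole, DMF, −20 °C to 0 °C
Reagents that add atoms: tert-butyldimethylsilyl chloride, CC(C)(C)[Si](C)(C)Cl
Why: Sterically controlled monosilylation (silyl chloride with imidazole) should take the C5 hydroxyl, which has only the vinylic C4–H beside it, in preference to the C6 hydroxyl, which is crowded by the ester-bearing C1 and hydrogen-bonded to the ester carbonyl, as is general for bulky silyl chlorides and 3-substituted cis-cyclohexa-3,5-diene-1,2-diols; no stereocentre is touched and the cold, buffered conditions avoid dehydration to a phenol.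

Step 3
Reactants: 3 ethyl (5S,6R)-5-(tert-butyldimethylsilyloxy)-6-hydroxycyclohexa-1,3-diene-1-carboxylate
Product: 4 ethyl (5S,6R)-5-(tert-butyldimethylsilyloxy)-6-(methoxymethoxy)cyclohexa-1,3-diene-1-carboxylate
Conditions: MOMCl, i-Pr2NEt, CH2Cl2, 0 °C to rt
Reagents that add atoms: chloromethyl methyl ether (MOMCl), COCCl
Why: O-Alkylation of the remaining C6 hydroxyl with the very reactive α-chloro ether under amine buffering (acetal-type etherification without acid or alkoxide) should not provoke silyl migration or aromatisation, and it leaves the two oxygens of the cis-diol chemically distinct, fluoride-labile at C5 and acid-labile at C6.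

Step 4
Reactants: 4 ethyl (5S,6R)-5-(tert-butyldimethylsilyloxy)-6-(methoxymethoxy)cyclohexa-1,3-diene-1-carboxylate
Product: 5 ethyl 5β-(tert-butyldimethylsilyloxy)-3α,4α-dihydroxy-6β-(methoxymethoxy)cyclohex-1-ene-1-carboxylate
Conditions: OsO4 (2 mol %), NMO (1.5 equiv), acetone/H2O (4:1), 0 °C to rt; Na2SO3 quench
Reagents that add atoms: osmium tetroxide, O=[Os](=O)(=O)=O (delivers both oxygen atoms; its oxo ligands are replenished by N-methylmorpholine N-oxide, C[N+]1([O-])CCOCC1, and water, O)
Why: Catalytic syn-dihydroxylation with OsO4 and an N-oxide co-oxidant is electrophilic and should therefore pick the disubstituted γ,δ-alkene C3=C4 over the trisubstituted, ester-conjugated C1=C2, approaching from the α face opposite the allylic C5 silyloxy group and the C6 ether, so that C3 and C4 are created together as the cis-diol trans to C5–O.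

Step 5
Reactants: 5 ethyl 5β-(tert-butyldimethylsilyloxy)-3α,4α-dihydroxy-6β-(methoxymethoxy)cyclohex-1-ene-1-carboxylate
Product: 6 ethyl 5β-(tert-butyldimethylsilyloxy)-3α,4α-(isopropylidenedioxy)-6β-(methoxymethoxy)cyclohex-1-ene-1-carboxylate
Conditions: 2,2-dimethoxypropane, PPTS (cat.), CH2Cl2, rt
Reagents that add atoms: 2,2-dimethoxypropane, COC(C)(C)OC
Why: Acid-catalysed transketalisation with the dimethyl ketal closes the cis-fused five-membered dioxolane on the only free diol (cis at C3/C4), and the weak acid PPTS should leave the secondary silyl ether and the methoxymethyl ether untouched.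

Step 6
Reactants: 6 ethyl 5β-(tert-butyldimethylsilyloxy)-3α,4α-(isopropylidenedioxy)-6β-(methoxymethoxy)cyclohex-1-ene-1-carboxylate
Product: 8 [5β-(tert-butyldimethylsilyloxy)-3α,4α-(isopropylidenedioxy)-6β-(methoxymethoxy)cyclohex-1-en-1-yl]methanol, via enal 7 (not isolated)
Conditions: i-Bu2AlH (2.5 equiv), CH2Cl2, −78 °C; aqueous potassium sodium tartrate work-up
Reagents that add atoms: none
Why: Ester reduction with the electrophilic aluminium hydride at low temperature is a clean 1,2-process for α,β-unsaturated esters (no conjugate reduction) that runs through the aldehyde to the allylic alcohol, and the ethers, the silyl ether and the ketal are inert to it.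

Step 7
Reactants: 8 [5β-(tert-butyldimethylsilyloxy)-3α,4α-(isopropylidenedioxy)-6β-(methoxymethoxy)cyclohex-1-en-1-yl]methanol
Product: 9 [5β-hydroxy-3α,4α-(isopropylidenedioxy)-6β-(methoxymethoxy)cyclohex-1-en-1-yl]methanol
Conditions: Bu4NF (1.2 equiv), THF, 0 °C to rt
Reagents that add atoms: none
Why: Fluoride-mediated desilylation, driven by the strength of the Si–F bond, should release only the C5 hydroxyl because the methoxymethyl ether and the ketal do not respond to fluoride, and it is done before any acyl group is present that could migrate under the basic conditions.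

Step 8
Reactants: 9 [5β-hydroxy-3α,4α-(isopropylidenedioxy)-6β-(methoxymethoxy)cyclohex-1-en-1-yl]methanol; 10 benzoyl chloride
Product: 12 [5β-(benzoyloxy)-3α,4α-(isopropylidenedioxy)-6β-(methoxymethoxy)cyclohex-1-en-1-yl]methyl benzoate, via C7 monobenzoate 11 (not isolated)
Conditions: BzCl (2.6 equiv), pyridine, DMAP (cat.), CH2Cl2, 0 °C to rt
Reagents that add atoms: benzoyl chloride (10), O=C(Cl)c1ccccc1
Why: DMAP-catalysed acylation with the acid chloride esterifies the only two free hydroxyls, the primary allylic C7–OH first and the secondary C5–OH next, so that the position of the benzoates is dictated by the protecting-group pattern and not by a rate difference between C5–OH and C6–OH; only O–H bonds react, so no stereocentre is affected.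

Step 9
Reactants: 12 [5β-(benzoyloxy)-3α,4α-(isopropylidenedioxy)-6β-(methoxymethoxy)cyclohex-1-en-1-yl]methyl benzoate
Product: 14 [(3R,4R,5R,6R)-5-(benzoyloxy)-3,4,6-trihydroxycyclohex-1-en-1-yl]methyl benzoate (CNP0198957.3), via MOM ether diol 13 (not isolated)
Conditions: TFA/H2O (9:1), 0 °C to rt; co-evaporation with toluene
Reagents that add atoms: none
Why: Acid-catalysed hydrolysis of the two acetal-type groups through oxocarbenium ions (the isopropylidene ketal first, the methoxymethyl ether second) should spare the benzoates, since ester hydrolysis and acyl migration are slow in cold aqueous acid and no C–O bond at a stereocentre is cleaved.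

**Compound list**

1 | ethyl benzoate | CCOC(=O)c1ccccc1 | starting material
2 | ethyl (5S,6R)-5,6-dihydroxycyclohexa-1,3-diene-1-carboxylate | CCOC(=O)C1=CC=C[C@H](O)[C@@H]1O | intermediate
3 | ethyl (5S,6R)-5-(tert-butyldimethylsilyloxy)-6-hydroxycyclohexa-1,3-diene-1-carboxylate | CCOC(=O)C1=CC=C[C@H](O[Si](C)(C)C(C)(C)C)[C@@H]1O | intermediate
4 | ethyl (5S,6R)-5-(tert-butyldimethylsilyloxy)-6-(methoxymethoxy)cyclohexa-1,3-diene-1-carboxylate | CCOC(=O)C1=CC=C[C@H](O[Si](C)(C)C(C)(C)C)[C@@H]1OCOC | intermediate
5 | ethyl 5β-(tert-butyldimethylsilyloxy)-3α,4α-dihydroxy-6β-(methoxymethoxy)cyclohex-1-ene-1-carboxylate | CCOC(=O)C1=C[C@@H](O)[C@@H](O)[C@H](O[Si](C)(C)C(C)(C)C)[C@@H]1OCOC | intermediate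
6 | ethyl 5β-(tert-butyldimethylsilyloxy)-3α,4α-(isopropylidenedioxy)-6β-(methoxymethoxy)cyclohex-1-ene-1-carboxylate | CCOC(=O)C1=C[C@H]2OC(C)(C)O[C@H]2[C@H](O[Si](C)(C)C(C)(C)C)[C@@H]1OCOC | intermediate
7 | 5β-(tert-butyldimethylsilyloxy)-3α,4α-(isopropylidenedioxy)-6β-(methoxymethoxy)cyclohex-1-ene-1-carbaldehyde (enal; not isolated) | O=CC1=C[C@H]2OC(C)(C)O[C@H]2[C@H](O[Si](C)(C)C(C)(C)C)[C@@H]1OCOC | intermediate
8 | [5β-(tert-butyldimethylsilyloxy)-3α,4α-(isopropylidenedioxy)-6β-(methoxymethoxy)cyclohex-1-en-1-yl]methanol | OCC1=C[C@H]2OC(C)(C)O[C@H]2[C@H](O[Si](C)(C)C(C)(C)C)[C@@H]1OCOC | intermediate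
9 | [5β-hydroxy-3α,4α-(isopropylidenedioxy)-6β-(methoxymethoxy)cyclohex-1-en-1-yl]methanol | OCC1=C[C@H]2OC(C)(C)O[C@H]2[C@H](O)[C@@H]1OCOC | intermediate
10 | benzoyl chloride | O=C(Cl)c1ccccc1 | starting material
11 | [5β-hydroxy-3α,4α-(isopropylidenedioxy)-6β-(methoxymethoxy)cyclohex-1-en-1-yl]methyl benzoate (C7 monobenzoate; not isolated) | O=C(OCC1=C[C@H]2OC(C)(C)O[C@H]2[C@H](O)[C@@H]1OCOC)c1ccccc1 | intermediate
12 | [5β-(benzoyloxy)-3α,4α-(isopropylidenedioxy)-6β-(methoxymethoxy)cyclohex-1-en-1-yl]methyl benzoate | O=C(OCC1=C[C@H]2OC(C)(C)O[C@H]2[C@H](OC(=O)c3ccccc3)[C@@H]1OCOC)c1ccccc1 | intermediate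
13 | [5β-(benzoyloxy)-3α,4α-dihydroxy-6β-(methoxymethoxy)cyclohex-1-en-1-yl]methyl benzoate (MOM ether diol; not isolated) | O=C(OCC1=C[C@@H](O)[C@@H](O)[C@H](OC(=O)c2ccccc2)[C@@H]1OCOC)c1ccccc1 | intermediate
14 | [(3R,4R,5R,6R)-5-(benzoyloxy)-3,4,6-trihydroxycyclohex-1-en-1-yl]methyl benzoate (CNP0198957.3) | O=C(OCC1=C[C@@H](O)[C@@H](O)[C@H](OC(=O)c2ccccc2)[C@@H]1O)c1ccccc1 | target

**Step count**

Total steps: 9. Longest linear sequence: 9 steps (1 to 14); benzoyl chloride 10 is bought and enters in step 8.

**Steps most likely to fail**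

Step 2. The two cis hydroxyls may be discriminated incompletely, or the silyl group may wander between them, which would scramble the positions that later receive benzoate and MOM. The fallback sets out from 2 and returns to the route at 14. It protects both hydroxyls alike and makes the distinction late, through the 1,3-relationship of O6 and O7.
- 2 would be bis-silylated (TBSOTf, 2,6-lutidine, CH2Cl2, −78 °C) to the 5,6-bis-TBS diene F1.
- F1 would be osmylated as in step 4 to the 3α,4α-diol F2, ketalised as in step 5 to the 3,4-acetonide F3, reduced with i-Bu2AlH to the allylic alcohol F4 and desilylated with Bu4NF to the 5,6,7-triol F5.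
- t-Bu2Si(OTf)2 with 2,6-lutidine (DMF, −40 to 0 °C) should bridge the primary O7 and the 1,3-related O6 as the six-membered cyclic silylene F6; a five-membered silylene across O5/O6 is strained and disfavoured.
- Only C5–OH is then free, and benzoylation (BzCl, pyridine, DMAP) should give the C5 benzoate silylene F7.
- HF·pyridine (THF, 0 °C) would open the silylene to the 6,7-diol F8, whose primary hydroxyl is benzoylated selectively (BzCl 1.05 equiv, 2,4,6-collidine, CH2Cl2, −40 °C) to the C5,C7-dibenzoate 3,4-acetonide F9 with free C6–OH.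
- Mild ketal hydrolysis (80% aqueous AcOH, 40 °C) would then give 14.

Step 3. Alkylation of the hindered, hydrogen-bonded C6 hydroxyl may be slow, and during that time the diene may dimerise by [4+2] cycloaddition or lose silanol or water to an aromatic ester. The fallback sets out from 3 and returns at 6; it postpones the alkylation until the diene is gone. 3 would be osmylated directly (OsO4 cat., NMO; same alkene and same face) to the C5-silylated 3α,4α,6β-triol F10. The cis C3/C4 diol would be ketalised (2,2-dimethoxypropane, PPTS) to the 6-hydroxy acetonide F11. This robust enoate would then be treated with MOMCl/i-Pr2NEt, at 40 °C if required, to give 6.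

Step 9. During the strongly acidic double deprotection the C5 benzoate may migrate to the neighbouring cis C6–OH or to the freed C4–OH, the allylic C7 benzoate may solvolyse, or cleavage of the MOM ether may stall. The fallback sets out from 12 and returns at 14. It divides the endgame into two chemoselective operations and removes the MOM group by non-hydrolytic dealkylation instead of hydrolysis. 12 would first be treated with 80% aqueous AcOH at 40 °C, which should remove only the ketal, and diol 13 would be isolated. 13 would then be exposed to Me2BBr (CH2Cl2, −78 °C, then aqueous NaHCO3): bromide attacks the boron-activated O–CH2–O carbon at a temperature where acyl transfer is frozen, giving 14. This path passes only through compounds already numbered (F0).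

**Further compounds**

F1 | step 2 | ethyl (5S,6R)-5,6-bis(tert-butyldimethylsilyloxy)cyclohexa-1,3-diene-1-carboxylate | CCOC(=O)C1=CC=C[C@H](O[Si](C)(C)C(C)(C)C)[C@@H]1O[Si](C)(C)C(C)(C)C
F2 | step 2 | ethyl 5β,6β-bis(tert-butyldimethylsilyloxy)-3α,4α-dihydroxycyclohex-1-ene-1-carboxylate | CCOC(=O)C1=C[C@@H](O)[C@@H](O)[C@H](O[Si](C)(C)C(C)(C)C)[C@@H]1O[Si](C)(C)C(C)(C)C
F3 | step 2 | ethyl 5β,6β-bis(tert-butyldimethylsilyloxy)-3α,4α-(isopropylidenedioxy)cyclohex-1-ene-1-carboxylate | CCOC(=O)C1=C[C@H]2OC(C)(C)O[C@H]2[C@H](O[Si](C)(C)C(C)(C)C)[C@@H]1O[Si](C)(C)C(C)(C)C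
F4 | step 2 | [5β,6β-bis(tert-butyldimethylsilyloxy)-3α,4α-(isopropylidenedioxy)cyclohex-1-en-1-yl]methanol | OCC1=C[C@H]2OC(C)(C)O[C@H]2[C@H](O[Si](C)(C)C(C)(C)C)[C@@H]1O[Si](C)(C)C(C)(C)C
F5 | step 2 | [5β,6β-dihydroxy-3α,4α-(isopropylidenedioxy)cyclohex-1-en-1-yl]methanol | OCC1=C[C@H]2OC(C)(C)O[C@H]2[C@H](O)[C@@H]1O
F6 | step 2 | O6,O7-(di-tert-butylsilylene) derivative of the 5,6,7-triol 3,4-acetonide (free C5–OH) | CC(C)(C)[Si]1(C(C)(C)C)OCC2=C[C@H]3OC(C)(C)O[C@H]3[C@H](O)[C@@H]2O1
F7 | step 2 | 5-O-benzoyl-O6,O7-(di-tert-butylsilylene) 3,4-acetonide | CC(C)(C)[Si]1(C(C)(C)C)OCC2=C[C@H]3OC(C)(C)O[C@H]3[C@H](OC(=O)c4ccccc4)[C@@H]2O1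
F8 | step 2 | [5β-(benzoyloxy)-6β-hydroxy-3α,4α-(isopropylidenedioxy)cyclohex-1-en-1-yl]methanol | OCC1=C[C@H]2OC(C)(C)O[C@H]2[C@H](OC(=O)c3ccccc3)[C@@H]1O
F9 | step 2 | [5β-(benzoyloxy)-6β-hydroxy-3α,4α-(isopropylidenedioxy)cyclohex-1-en-1-yl]methyl benzoate | O=C(OCC1=C[C@H]2OC(C)(C)O[C@H]2[C@H](OC(=O)c3ccccc3)[C@@H]1O)c1ccccc1
F10 | step 3 | ethyl 5β-(tert-butyldimethylsilyloxy)-3α,4α,6β-trihydroxycyclohex-1-ene-1-carboxylate | CCOC(=O)C1=C[C@@H](O)[C@@H](O)[C@H](O[Si](C)(C)C(C)(C)C)[C@@H]1O
F11 | step 3 | ethyl 5β-(tert-butyldimethylsilyloxy)-6β-hydroxy-3α,4α-(isopropylidenedioxy)cyclohex-1-ene-1-carboxylate | CCOC(=O)C1=C[C@H]2OC(C)(C)O[C@H]2[C@H](O[Si](C)(C)C(C)(C)C)[C@@H]1O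
F0 | step 9 | none | none
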